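Start from 93.4 %. That is the excess of right-handed over left-handed substrate in the violet flask at its last reading, 30.0 h, which is well inside 2.5 d. It already stands above the 90 % wanted.

| flask | left-handed substrate | right-handed substrate | gas | precatalyst | remark | time |
|---|---|---|---|---|---|---|
| violet | 0.10 M | 0.10 M | 40 mM (held) | 1.5 mM | the very flask that is asked about, followed so far |  |
| teal | 0.050 M | 0.050 M | 40 mM (held) | 1.5 mM | run made earlier |  |
| flask | 0.10 M | 0.10 M | 40 mM (held) | 1.5 mM |  | 2.5 d |

violet run (percent of the left-handed substrate and right-handed substrate together charged)

| time / h | right-handed substrate / % | left-handed substrate / % |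
|---|---|---|
| 4.00 | 50.0 | 44.5 |
| 8.00 | 49.5 | 31.5 |
| 12.0 | 49.5 | 19.6 |
| 15.0 | 49.1 | 13.2 |
| 20.0 | 48.3 | 6.2 |
| 25.0 | 47.5 | 2.8 |
| 30.0 | 47.1 | 1.6 |

teal run (percent of the left-handed substrate and right-handed substrate together charged)

| time / d | right-handed substrate / % | left-handed substrate / % |
|---|---|---|
| 0.333 | 49.8 | 29.7 |
| 0.625 | 48.6 | 11.5 |
| 1.04 | 47.2 | 2.3 |
| 1.25 | 47.1 | 1.2 |
| 1.67 | 46.2 | 0.2 |
| 2.00 | 45.9 | 0 |
| 2.50 | 44.5 | 0.6 |

(standard deviation of a reading: 0.3 percentage points)

- catalyst is single-handed; left-handed substrate and right-handed substrate are mirror images of each other, charged as a racemate, each of them at the stated concentration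
- the numbers in the tables scatter with a standard deviation of 0.3 percentage points
- at the start none of the gas is in solution

- whether the excess of right-handed substrate over left-handed substrate among what is left of the two reaches 90 % by 2.5 d (yes / no)
- the highest excess of right-handed substrate over left-handed substrate among what is left of the two up to 2.5 d

Bound the top with two extreme flasks. Let the violet flask stop dead at its last reading, and the top is 93.4 %. Let it burn the left-handed substrate to nothing and leave the right-handed untouched, and the top is 100 %. Expect the real flask between them. In the teal run both substrates went on falling: the left-handed to 0.2 % at 1.67 d, the right-handed to 44.5 % at 2.50 d.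

Now place it. Divide the logarithm of the fraction of left-handed substrate remaining by the same logarithm for the right-handed. This selectivity factor, read at the violet flask's last point, is 57.6. Assume it holds. Then the left-handed fraction is the right-handed fraction raised to that power. The ratio of their rates of fall is the factor times left-handed over right-handed. That ratio crosses one at an excess of 96.6 %; beyond it the right-handed substrate falls faster.

Violet and teal both read 47.1 % right-handed at 30.0 h, so borrow teal's last reading for the violet flask. The left-handed substrate is then 0.0607 %, and the excess is 99.7 %.

The forecast says yes and 99.6 %, noting “it passes 90% at about 27 h”. My figure differs from it by 0.10 percentage points.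

The violet flask gives yes and 99.6 %.

    partner + catalyst + left-handed substrate → catalyst + left-handed product (k = 7700 /M²/h)
    partner + catalyst + right-handed substrate → catalyst + right-handed product (k = 128 /M²/h)
    catalyst ⇌ dormant form (K = 8.97, k = 0.0731 /h)
    partner + precatalyst → catalyst + spent reagent (k = 1.83 /M/h)
    gas ⇌ partner, rate k5*(csat - [partner]) (kL = 0.946 /h)

At 0.362 d the violet flask's partner goes 36 times faster to the left-handed substrate than to the right-handed, but at 2.50 d, with 0.0831 % against 45.0 %, the factor puts that ratio at 0.106, past the crossing. The teal run's readings cross between 1.25 d, excess 95.0 %, and 1.67 d, excess 99.1 %.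

The numbers in the tables come from a simulation from invented constants; the scatter is artificial.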